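In a one-step world with steady catalyst, the substrate left shrinks by the same factor in each equal stretch of time. The north-west run is not that world.

| flask | substrate | free catalyst | remark | time |
|---|---|---|---|---|
| north-west | 0.13 M | 0.25 mM | run made earlier |  |
| north-east | 0.13 M | 0.12 mM | run made earlier |  |
| east | 0.13 M | 0.50 mM | run made earlier |  |
| south | 0.065 M | 0.25 mM | run made earlier |  |
| cedar | 0.13 M | 0.25 mM | a single well-mixed tank run continuously and read at steady state, 1.0 h in it on average |  |
| ash | 0.13 M | 0.25 mM | a closed flask charged with all of it at once and left for 1.0 h | 1.0 h |
| alder | 0.13 M (fed, over 1.00 h) | 0.25 mM | a stirred flask in which substrate is dosed at a steady rate over 1.00 h without added volume, worked up at 1.0 h | 1.0 h |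

| run | time / min | product / % |
|---|---|---|
| north-west | 4.00 | 5.5 |
| north-west | 12.0 | 14.1 |
| north-west | 20.0 | 20.1 |
| north-west | 30.0 | 26.6 |
| north-west | 50.0 | 34.1 |
| north-west | 60.0 | 37.3 |
| north-east | 3.00 | 2.3 |
| north-east | 5.00 | 3.6 |
| north-east | 8.00 | 5.6 |
| north-east | 12.0 | 7.7 |
| north-east | 20.0 | 12.2 |
| north-east | 40.0 | 19.7 |
| east | 6.00 | 14.6 |
| east | 12.0 | 23.6 |
| east | 20.0 | 31.2 |
| east | 25.0 | 34.2 |
| east | 30.0 | 37.0 |
| east | 40.0 | 41.5 |
| south | 8.00 | 10.6 |
| south | 15.0 | 17.1 |
| south | 20.0 | 20.9 |
| south | 30.0 | 26.1 |
| south | 40.0 | 30.8 |

(readings scatter by 0.3 percentage points)

- the set-up with the highest amount of product at the outlet or at the end, in percent of the substrate put in ("none" if the first two lie within 2 percentage points) (cedar / ash / alder / none)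
- amount of product at the outlet or at the end, in percent of the substrate put in, cedar
- amount of product at the outlet or at the end, in percent of the substrate put in, ash
- amount of product at the outlet or at the end, in percent of the substrate put in, alder

In the north-west run the first 30.0 min leaves 73.4% of the substrate, but the next stretch of equal length keeps 85.4% of what it starts with, which is more, so the reaction slows. The south run, with half the substrate, stands 0.5 percentage points from north-west at the same time, and a reading is good to 0.3 points. So we read the percentage as unchanged by the amount of substrate, within the scatter of two readings (pseudo-first-order in substrate), and we read the slowing as free catalyst fading with the clock.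

Ash then costs no reckoning. It has the north-west charge and time, so we take that run's last reading, 37.3%.

Alder needs one step more. A portion of substrate arriving at some moment meets the same fading catalyst, so it survives to the end by the ratio of the closed flask's fraction left at the end to its fraction left at arrival. The steady dosing averages this over arrival times. One over the fraction left is 1 at the start, 1.36 at 30.0 min and 1.59 at 60.0 min, and Simpson's rule gives 1.34. This is the arrival factor, the mean over the dosing of one over the fraction of substrate a closed flask still holds. Alder's substrate left is ash's multiplied by it, 84.1%, so we expect 15.9% product. Cedar, a tank at one standing level of catalyst, lies outside this factor, and there we take the forecast's figure unchecked.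

The forecast names ash as best, with cedar 30%, ash 37.2% and alder 16.3%, which stands 0.40 points above our alder. Its ground: “Catalyst dying second order in itself fits”.

The flasks give cedar 30.4%, ash 37.3% and alder 16.0%, so the best is ash.

    2 free catalyst → spent catalyst (k = 1.60 M⁻¹ s⁻¹)
    substrate + free catalyst → free catalyst + product (k = 1.10 M⁻¹ s⁻¹)

Alder comes to 16.0%. At 0.500 h alder held 41.0% of its charged catalyst as free catalyst and 59.0% as spent catalyst, and ash held 41.0% and 59.0%. The factor 1.34 goes on to alder left for 10.0 h, when ash has 31.1% of its substrate left. Multiplying gives 41.7% left and 58.3% product, and alder at that time stands at 58.3%.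

The readings come from a simulation from invented constants, noise included.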